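The earlier runs and the new flask stem from a simulated flask from invented constants; noise was put on by code.

The ratio τ/t of two times tells whether the noon flask still holds solid substrate feeding its dissolved starting material at the asked time t = 6.0 min; τ is the life of the solid, its charge over the rate F at which it enters solution.

| flask | solid substrate | fresh partner | coupling partner | remark | time |
|---|---|---|---|---|---|
| noon | 20 mM | 19 mM | 80 mM (in portions, 2) | the very flask that is asked about, followed so far; portions every 30 s |  |
| autumn | 10 mM | 19 mM | 80 mM (in portions, 2) | run made earlier; portions every 30 s |  |
| flask | 20 mM | 19.0 mM | 80.0 mM (in portions, 2) | the portions of coupling partner follow each other after 30 s, the first at the start | 6.0 min |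

- noon (time / min: target / %, starting material / %): 0.500: 0, 7.7; 1.00: 0.2, 11.2; 1.50: 0.2, 11.5; 2.00: 2.3, 11.5; 2.50: 4.6, 10.7; 3.00: 6.0, 10.5
- autumn (time / min: target / %, starting material / %): 1.00: 0.7, 19.9; 2.00: 4.9, 22.1; 3.00: 12.4, 22.1; 4.00: 20.6, 8.9; 5.00: 26.4, 2.8; 6.00: 31.4, 1.4

(each reading ± 0.5 percentage points)

- percentages count the solid substrate that a species holds: one homo product or side product counts as two
- solid, in amounts per volume of the solution: solid substrate
- the analysis behind the earlier runs scatters by 0.5 percentage points, standard deviation
- on the list of suspects stand: starting material + coupling partner -> open intermediate; open intermediate + second intermediate -> target; coupling partner + fresh partner -> second intermediate; starting material + open intermediate -> side product; solid substrate <-> starting material; 2 open intermediate -> homo product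
- at the start none of the solid substrate is in solution
- starting material means what is dissolved; the solid is not counted in it

* concentration of target at 6.0 min, in mM
* concentration of starting material at 6.0 min, in mM
* concentration of fresh partner at 6.0 min, in mM

Starting material stands at 2.30 mM in the noon run at 2.00 min and at 2.21 mM in the autumn run at 3.00 min, although noon has twice the solid. This level, a quasi-steady state, does not follow the solid charge, so one F is assumed for both flasks. The autumn level breaks between 3.00 min and 4.00 min, from 22.1% to 8.9%. Replacing the dissolving curve by its mean, with the autumn charge spent at the middle of that interval, gives F = 2.86 mM min⁻¹. The noon solid then lasts τ = 7.00 min, and a break at either end of the interval moves τ between 6.00 min and 8.00 min. Since τ/t = 1.17, my reckoning leaves 2.86 mM of solid at t, with starting material at its noon mean, 2.21 mM.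

The forecast, lower than this on starting material, gives 4.1 mM of target, 1.9 mM of starting material and 13 mM of fresh partner, on the ground: “solid remains and A sits near 2 mM, drifting down slowly”.

The noon flask gives 3.59 mM of target, 2.47 mM of starting material and 1.46 mM of fresh partner.

    starting material + coupling partner → open intermediate (k = 0.230 L mol⁻¹ s⁻¹)
    open intermediate + second intermediate → target (k = 0.560 L mol⁻¹ s⁻¹)
    coupling partner + fresh partner → second intermediate (k = 0.120 L mol⁻¹ s⁻¹)
    starting material + open intermediate → side product (k = 4.20 L mol⁻¹ s⁻¹)
    solid substrate ⇌ starting material, rate k5*(cs5 - [starting material]) while solid is left; crystals form when [starting material] > cs5 (solubility = 8.70 mM, k = 0.00760 s⁻¹)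
    2 open intermediate → homo product (k = 0.230 L mol⁻¹ s⁻¹)

The reckoned τ = 7.00 min is longer than t, and the noon flask still holds 2.01 mM of solid at 6.00 min, against the reckoned 2.86 mM. The neighbouring flask is the same recipe with 320 mM of coupling partner. With its dissolved level taken as zero, an assumption of this reckoning, the dissolving constant times the solubility gives F = 3.97 mM min⁻¹, so the reckoned τ = 5.04 min, shorter than t. At 6.00 min that flask holds 0% of its solid substrate charge and 0.0709 mM of starting material.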